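**Retrosynthetic overview**
1. Target ⇐ angeloylation of the C2 alcohol; the C4 methylene is unmasked just before by selenoxide elimination of a CH–CH2SePh unit.
2. Key step: SmI2 reductive enal/enone cyclisation–aldol cascade on an acyclic chain; the C3a–C7a bond closes the cyclohexane first, then the C1–C2 aldol closes the cyclopentane in the same flask.
3. The methylene is carried masked through the cascade so that the enal has only one acceptor carbon (C3a); the unmasked 2,4-dienal would also offer its CH2 terminus.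
4. Cascade precursor ⇐ Wittig two-carbon extension (C3, C2), α-methylenation/selenol masking (C4) and cross-metathesis with methyl vinyl ketone (C1, acetyl).
5. C6/C7 stereodiad ⇐ anti-selective Brown-type γ-isopropylallylboration of 4,4-dimethoxybutanal.

Assumption: 4,4-dimethoxybutanal (1) is taken as purchasable (otherwise one DIBAL reduction of methyl 4,4-dimethoxybutanoate); carbon labels C1–C7a are the octahydro-1H-indene locants of the target, and the C4 centre of 12–17 is a mixture of epimers that is erased in step 8.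

Step 1
Reactants: 1 4,4-dimethoxybutanal; 2 (E)-4-methylpent-2-ene
Product: 6 (4R,5S)-1,1-dimethoxy-5-(propan-2-yl)hept-6-en-4-ol, via allylpotassium 3 (not isolated), via allylborane 4 (not isolated), via borinate 5 (not isolated)
Conditions: 2, KOt-Bu, n-BuLi, THF, −78 to −50 °C; (−)-Ipc2BOMe, −78 °C; BF3·OEt2; 1, −78 °C; NaOH, H2O2, rt
Reagents that add atoms: none
Why: Brown-type allylboration with an (E)-γ-isopropylallyl borane goes through a chair Zimmerman–Traxler transition state to the anti homoallylic alcohol, and the isopinocampheyl groups derived from (+)-α-pinene deliver the allyl unit to the Si face of the aldehyde, which sets C6 (R) and C7 (S).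

Step 2
Reactants: 6 (4R,5S)-1,1-dimethoxy-5-(propan-2-yl)hept-6-en-4-ol
Product: 7 (4R,5S)-1,1-dimethoxy-5-(propan-2-yl)hept-6-en-4-yl acetate
Conditions: Ac2O, pyridine, DMAP (cat.), CH2Cl2, 0 °C to rt
Reagents that add atoms: acetic anhydride, CC(=O)OC(C)=O
Why: Nucleophile-catalysed O-acetylation installs the C6 acetate of the target early, with retention at C6, so that only one hydroxyl (C2) is created later.

Step 3
Reactants: 7 (4R,5S)-1,1-dimethoxy-5-(propan-2-yl)hept-6-en-4-yl acetate; 8 but-3-en-2-one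
Product: 9 (3E,5S,6R)-9,9-dimethoxy-2-oxo-5-(propan-2-yl)non-3-en-6-yl acetate
Conditions: 8 (4 equiv), second-generation Hoveyda–Grubbs catalyst [RuCl2(H2IMes)(=CH-C6H4-2-O-i-Pr)] (5 mol%), CH2Cl2, 40 °C
Reagents that add atoms: none
Why: Olefin cross-metathesis of the only alkene in 7 with the electron-poor partner gives the E-enone (C7a=C1, acetyl) and touches no stereocentre.

Step 4
Reactants: 9 (3E,5S,6R)-9,9-dimethoxy-2-oxo-5-(propan-2-yl)non-3-en-6-yl acetate
Product: 10 (4R,5S,6E)-1,8-dioxo-5-(propan-2-yl)non-6-en-4-yl acetate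
Conditions: TFA/H2O (1:1), CHCl3, 0 °C
Reagents that add atoms: water, O
Why: Acid hydrolysis of the dimethyl acetal frees the C3a aldehyde under conditions that leave the acetate and the enone alone.

Step 5
Reactants: 10 (4R,5S,6E)-1,8-dioxo-5-(propan-2-yl)non-6-en-4-yl acetate
Product: 12 (4R,5S,6E)-1,8-dioxo-2-[(phenylselanyl)methyl]-5-(propan-2-yl)non-6-en-4-yl acetate, via α-methylene aldehyde 11 (not isolated)
Conditions: CH2=NMe2+ I− (1.3 equiv), Et3N, CH2Cl2, rt; then PhSeH (1.4 equiv), 0 °C
Reagents that add atoms: N,N-dimethylmethyleneiminium iodide (Eschenmoser's salt), C=[N+](C)C.[I-]; benzeneselenol, [SeH]c1ccccc1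
Why: Mannich reaction with the preformed iminium salt and amine elimination (Eschenmoser α-methylenation) gives the 2-substituted acrolein, which takes up the selenol by conjugate addition much faster than the β-substituted enone; the C4 centre is not controlled and is removed in step 8.

Step 6
Reactants: 12 (4R,5S,6E)-1,8-dioxo-2-[(phenylselanyl)methyl]-5-(propan-2-yl)non-6-en-4-yl acetate; 13 2-(triphenyl-λ5-phosphanylidene)acetaldehyde
Product: 14 (2E,6R,7S,8E)-1,10-dioxo-4-[(phenylselanyl)methyl]-7-(propan-2-yl)undeca-2,8-dien-6-yl acetate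
Conditions: 13 (1.2 equiv), benzene, 60 °C
Reagents that add atoms: none
Why: Wittig reaction of the stabilised formyl ylide is selective for the aldehyde over the methyl ketone and gives the E-enal (C3a=C3, C2 aldehyde).

Step 7
Reactants: 14 (2E,6R,7S,8E)-1,10-dioxo-4-[(phenylselanyl)methyl]-7-(propan-2-yl)undeca-2,8-dien-6-yl acetate
Product: 16 (1R,2S,3aR,6R,7S,7aR)-1-acetyl-2-hydroxy-4-[(phenylselanyl)methyl]-7-(propan-2-yl)octahydro-1H-inden-6-yl acetate, via cyclohexane keto aldehyde 15 (not isolated)
Conditions: SmI2 (2.3 equiv, added slowly), HMPA, t-BuOH (2 equiv), THF (0.01 M), −78 °C, then 0 °C; aq. NH4Cl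
Reagents that add atoms: none
Why: Proposed new method: two-electron reductive β,β-coupling of the enal (C3a) and the enone (C7a) by SmI2 closes the cyclohexane 6-exo through a chair with the isopropyl group and both side arms equatorial and the acetate axial (C3a and C7a trans, C7a trans to C7), and the trivalent samarium enolate of the methyl ketone then adds to the C2 aldehyde, regenerated by C-protonation of the enal-derived enolate, through a chelated Zimmerman–Traxler transition state that puts acetyl and hydroxyl cis on the trans-fused cyclopentane (C1, C2); the closest known reaction type is the SmI2 or cathodic hydrodimerisation of enones followed by aldol closure to 2-acylcyclopentanols.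

Step 8
Reactants: 16 (1R,2S,3aR,6R,7S,7aR)-1-acetyl-2-hydroxy-4-[(phenylselanyl)methyl]-7-(propan-2-yl)octahydro-1H-inden-6-yl acetate
Product: 18 (1R,2S,3aR,6R,7S,7aR)-1-acetyl-2-hydroxy-4-methylidene-7-(propan-2-yl)octahydro-1H-inden-6-yl acetate, via selenoxide 17 (not isolated)
Conditions: H2O2 (30%), pyridine, CH2Cl2, 0 °C to rt
Reagents that add atoms: none
Why: Selenide oxidation and syn selenoxide elimination at room temperature; the only β-hydrogen is on C4, so the exocyclic methylene is the sole alkene formed and both C4 epimers converge.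

Step 9
Reactants: 18 (1R,2S,3aR,6R,7S,7aR)-1-acetyl-2-hydroxy-4-methylidene-7-(propan-2-yl)octahydro-1H-inden-6-yl acetate; 19 (2Z)-2-methylbut-2-enoic acid (angelic acid)
Product: 21 (1R,2S,3aR,6R,7S,7aR)-1-acetyl-6-(acetyloxy)-4-methylidene-7-(propan-2-yl)octahydro-1H-inden-2-yl (2Z)-2-methylbut-2-enoate, via mixed anhydride 20 (not isolated)
Conditions: 19, 2,4,6-Cl3C6H2COCl, Et3N, toluene, rt; then 18, toluene, 75 °C (no DMAP)
Reagents that add atoms: none
Why: Yamaguchi-type esterification through the mixed anhydride acylates the C2 alcohol at the less hindered angeloyl carbonyl with retention at C2, and leaving out DMAP avoids Z-to-E isomerisation to the tiglate.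

**Compound list**
1 | 4,4-dimethoxybutanal | COC(OC)CCC=O | starting material
2 | (E)-4-methylpent-2-ene | C/C=C/C(C)C | starting material
3 | (E)-(4-methylpent-2-en-1-yl)potassium | [K]C/C=C/C(C)C | intermediate
4 | (E)-B-(4-methylpent-2-en-1-yl)diisopinocampheylborane, isopinocampheyl groups as in (−)-Ipc2BOMe | CC(C)/C=C/CB([C@@H]1C[C@@H]2C[C@H]([C@H]1C)C2(C)C)[C@@H]1C[C@@H]2C[C@H]([C@H]1C)C2(C)C | intermediate
5 | diisopinocampheylborinate of alcohol 6 (O–B ester at C4 of the heptenol) | COC(OC)CC[C@@H](OB([C@@H]1C[C@@H]2C[C@H]([C@H]1C)C2(C)C)[C@@H]1C[C@@H]2C[C@H]([C@H]1C)C2(C)C)[C@@H](C(C)C)C=C | intermediate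
6 | (4R,5S)-1,1-dimethoxy-5-(propan-2-yl)hept-6-en-4-ol | COC(OC)CC[C@@H](O)[C@@H](C(C)C)C=C | intermediate
7 | (4R,5S)-1,1-dimethoxy-5-(propan-2-yl)hept-6-en-4-yl acetate | COC(OC)CC[C@@H](OC(C)=O)[C@@H](C(C)C)C=C | intermediate
8 | but-3-en-2-one (methyl vinyl ketone) | CC(=O)C=C | starting material
9 | (3E,5S,6R)-9,9-dimethoxy-2-oxo-5-(propan-2-yl)non-3-en-6-yl acetate | COC(OC)CC[C@@H](OC(C)=O)[C@@H](C(C)C)/C=C/C(C)=O | intermediate
10 | (4R,5S,6E)-1,8-dioxo-5-(propan-2-yl)non-6-en-4-yl acetate | O=CCC[C@@H](OC(C)=O)[C@@H](C(C)C)/C=C/C(C)=O | intermediate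
11 | (4R,5S,6E)-2-methylidene-1,8-dioxo-5-(propan-2-yl)non-6-en-4-yl acetate | O=CC(=C)C[C@@H](OC(C)=O)[C@@H](C(C)C)/C=C/C(C)=O | intermediate
12 | (4R,5S,6E)-1,8-dioxo-2-[(phenylselanyl)methyl]-5-(propan-2-yl)non-6-en-4-yl acetate, both C2 epimers | O=CC(C[Se]c1ccccc1)C[C@@H](OC(C)=O)[C@@H](C(C)C)/C=C/C(C)=O | intermediate
13 | 2-(triphenyl-λ5-phosphanylidene)acetaldehyde | O=CC=P(c1ccccc1)(c1ccccc1)c1ccccc1 | starting material
14 | (2E,6R,7S,8E)-1,10-dioxo-4-[(phenylselanyl)methyl]-7-(propan-2-yl)undeca-2,8-dien-6-yl acetate, both C4 epimers | O=C/C=C/C(C[Se]c1ccccc1)C[C@@H](OC(C)=O)[C@@H](C(C)C)/C=C/C(C)=O | intermediate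
15 | (1R,2S,3R,4R)-4-(2-oxoethyl)-3-(2-oxopropyl)-5-[(phenylselanyl)methyl]-2-(propan-2-yl)cyclohexyl acetate, both C5 epimers (present in the flask as its samarium enolates) | c1ccccc1[Se]CC1C[C@@H](OC(C)=O)[C@@H](C(C)C)[C@H](CC(C)=O)[C@H]1CC=O | intermediate
16 | (1R,2S,3aR,6R,7S,7aR)-1-acetyl-2-hydroxy-4-[(phenylselanyl)methyl]-7-(propan-2-yl)octahydro-1H-inden-6-yl acetate, both C4 epimers | c1ccccc1[Se]CC1C[C@@H](OC(C)=O)[C@@H](C(C)C)[C@@H]2[C@@H](C(C)=O)[C@@H](O)C[C@@H]12 | intermediate
17 | Se-oxide (selenoxide) of 16 | O=[Se](c1ccccc1)CC1C[C@@H](OC(C)=O)[C@@H](C(C)C)[C@@H]2[C@@H](C(C)=O)[C@@H](O)C[C@@H]12 | intermediate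
18 | (1R,2S,3aR,6R,7S,7aR)-1-acetyl-2-hydroxy-4-methylidene-7-(propan-2-yl)octahydro-1H-inden-6-yl acetate | C=C1C[C@@H](OC(C)=O)[C@@H](C(C)C)[C@@H]2[C@@H](C(C)=O)[C@@H](O)C[C@@H]12 | intermediate
19 | (2Z)-2-methylbut-2-enoic acid (angelic acid) | C/C=C(/C)C(=O)O | starting material
20 | (2Z)-2-methylbut-2-enoic 2,4,6-trichlorobenzoic anhydride | C/C=C(/C)C(=O)OC(=O)c1c(Cl)cc(Cl)cc1Cl | intermediate
21 | (1R,2S,3aR,6R,7S,7aR)-1-acetyl-6-(acetyloxy)-4-methylidene-7-(propan-2-yl)octahydro-1H-inden-2-yl (2Z)-2-methylbut-2-enoate | C=C1C[C@@H](OC(C)=O)[C@@H](C(C)C)[C@@H]2[C@@H](C(C)=O)[C@@H](OC(=O)/C(C)=C\C)C[C@@H]12 | target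

**Totals**
Total step count: 9. Longest linear sequence: 9 steps (1 → 21).

**Three steps most likely to fail, each with a fallback**

Step 7 (reductive cyclisation–aldol cascade). The risks are simple conjugate reduction or pinacol coupling of the enal, protonation of the ketone enolate before the aldol, and aldol of the aldehyde enolate onto the ketone instead. The fallback sets out from 14 and turns the cascade into two separate closures. The SmI2/HMPA coupling is run with exactly two equivalents of SmI2 and quenched cold with methanol, so that both samarium enolates are protonated and the cyclohexane keto aldehyde 15 is isolated. The cyclopentane is then closed in its own step by an amine-catalysed 5-enolexo aldol (the appropriate enantiomer of proline to give 16, DMSO, rt), in which only the C1 enamine can reach the aldehyde. The fallback comes back to the route at 16 and makes no compound outside the list (F0).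

Step 3 (cross-metathesis). The alkene carries an allylic carbon bearing isopropyl next to the acetoxy carbon and may be too hindered. The fallback sets out from 7 and builds the enone by olefination. Ozonolysis (O3, CH2Cl2, −78 °C; Me2S) gives (2R,3R)-6,6-dimethoxy-1-oxo-2-(propan-2-yl)hexan-3-yl acetate F1. This α-branched β-acetoxy aldehyde is used at once in a Wittig reaction with 1-(triphenyl-λ5-phosphanylidene)propan-2-one (CH2Cl2, rt), and the fallback comes back at 9.

Step 9 (angeloylation). The risks are slow acylation of the hindered β-hydroxy ketone, Z-to-E isomerisation to the tiglate, and β-elimination on heating with amine. The fallback sets out from 18 and builds the Z-alkene on the substrate. The alcohol is esterified (DCC, CH2Cl2, 0 °C) with 2-[bis(2,2,2-trifluoroethoxy)phosphoryl]propanoic acid to give (1R,2S,3aR,6R,7S,7aR)-1-acetyl-6-(acetyloxy)-4-methylidene-7-(propan-2-yl)octahydro-1H-inden-2-yl 2-[bis(2,2,2-trifluoroethoxy)phosphoryl]propanoate F2. Still–Gennari olefination of F2 with acetaldehyde (KHMDS, 18-crown-6, THF, −78 °C) then comes back at 21.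

**Further compounds**
F0 | step 7 | none | none
F1 | step 3 | (2R,3R)-6,6-dimethoxy-1-oxo-2-(propan-2-yl)hexan-3-yl acetate | COC(OC)CC[C@@H](OC(C)=O)[C@@H](C(C)C)C=O
F2 | step 9 | (1R,2S,3aR,6R,7S,7aR)-1-acetyl-6-(acetyloxy)-4-methylidene-7-(propan-2-yl)octahydro-1H-inden-2-yl 2-[bis(2,2,2-trifluoroethoxy)phosphoryl]propanoate | C=C1C[C@@H](OC(C)=O)[C@@H](C(C)C)[C@@H]2[C@@H](C(C)=O)[C@@H](OC(=O)C(C)P(=O)(OCC(F)(F)F)OCC(F)(F)F)C[C@@H]12
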